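## The problem

Target 14 is a diarylmethane: two fully substituted benzene rings share one CH2 group. It has no stereocenter, so the whole difficulty is one of position, not of space. Ring A is numbered C1 (OMe), C2 (Me), C3 (OH), C4 (bridge CH2), C5 (OMe), C6 (isobutyryl). Ring B is numbered C1' (bridge CH2), C2' (OH), C3' (Me), C4' (OH), C5' (isobutyryl), C6' (OH).

Ring A has its two methyl ethers beside the ketone and its only free hydroxyl para to it. Partial alkylation of an acylphloroglucinol attacks the para oxygen first, so that oxygen must carry a removable group while the two chelated ortho hydroxyls are methylated. The bridge cannot be made cleanly by condensing two phloroglucinol monomers with formaldehyde, because homo- and hetero-dimers form side by side. The two rings must therefore be attached to the CH2 in separate events.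

Three features are fragile. The methyl ethers ortho to the ring A ketone are cleaved by strong oxophilic Lewis acids. The electron-rich Ar–CH2–Ar bond is broken by ipso-protonation under strong acid. The free polyphenols oxidise in air under base.

The feature that makes the key step possible lies in ring B. C1'–C2'–C3' is the skeleton of a ketone: C2' is the carbonyl carbon, C1' an alpha carbon bearing the bridge CH2, and C3' an alpha carbon bearing the methyl group. C4'–C5'–C6' is a malonyl unit whose middle carbon is unsubstituted until the last acylation. Ring B can therefore be grown on a ring A–CH2–CH2–CO–CH2–CH3 chain in which the bridge carbon is already present as the beta carbon of the ketone.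

## Retrosynthesis

**14 from 13.** The O–benzyl bond at ring A C3 is cut last. The benzyl ether marks the para oxygen from the second step onward. It also keeps the C3 hydroxyl from forming a lactol with the side-chain ketone of 8 and from being acylated in the key step. A methyl group could not be removed selectively next to two other methyl ethers. Hydrogenolysis is neutral and is asked only to spare two aryl ketones, one chelated and one hindered.

**13 from 12 and 2.** The C5'–C(=O) bond is cut. C5' is the only aromatic C–H in 12, because ring A is hexasubstituted, so the regiochemistry of a Friedel–Crafts acylation is automatic. Carrying the acyl group on the three-carbon unit of the key step would load that step with a tricarbonyl electrophile. The forward reaction needs a Lewis acid mild enough for the ortho-methoxy ketone, the benzyl ether and the diarylmethane.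

**12 from 8 and 9 (key disconnection).** The C1'–C6' and C3'–C4' bonds are cut, which dissolves ring B completely. The neighbouring cut, between the bridge carbon and C1', would require benzylation of a free phloroglucinol such as 1, which has two reactive carbons and over-alkylates. The acylated ring B monomer 3 behaves better and is kept as the fallback. The chosen cut leaves an open-chain ketone 8 and the commercial acid chloride 9. The forward reaction passes through silyl enol ether 10 and acid chloride 11. It must close the ring through carbon and not through the enol oxygen.

**8 from 6 and 7.** The bond between ring A C4 and the bridge carbon is cut. A Heck reaction of aryl iodide 6 with allylic alcohol 7 gives the saturated ketone at the correct oxidation level in one step. The neighbouring cut, between the bridge carbon and the alpha carbon, would need a self-ionising ring A benzylic halide and the less substituted enolate of an unsymmetrical four-carbon ketone. A longer alternative through a carboxylic acid derivative and an ethyl organometallic would have to discriminate against the ring A ketone. The Heck reaction is asked to insert an alkene into a doubly ortho-substituted aryl–palladium bond.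

**6 from 5.** The C–I bond is cut. Compound 5 has one free ring position, activated by two ortho and one para alkoxy groups, so electrophilic iodination has no regiochemical choice.

**5 from 4, and 4 from 3.** The three O–alkyl bonds are cut in the order set by acidity. The para hydroxyl of 3 is the most acidic and is not chelated, so it takes the benzyl group first. The two chelated ortho hydroxyls of 4 are then methylated under forcing conditions. Each step removes one or two carbons and no skeletal complexity. The first must stop at mono-alkylation.

**3 from 1 and 2.** The aryl–acyl bond is cut. The two free ring carbons of 1 are equivalent, and the first acyl group deactivates the ring toward a second. Compound 3 is also ring B of the target with its acyl group in place, which the fallback for the key step uses.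

## Roads not taken

**Alternative 1: aryne insertion to place the ring A acyl group.** The cut runs through ring A at C6–C(=O) and C1–O. In the forward direction the silylaryl triflate 3-(benzyloxy)-5-methoxy-2-methyl-6-(trimethylsilyl)phenyl trifluoromethanesulfonate A1 releases the C1–C6 aryne on treatment with fluoride. The aryne inserts into the C–O bond of isobutyric acid A2 and gives the ortho-hydroxyaryl ketone A3. O-Methylation of A3 would give 5, after which the route would be the present one.

- Merits: the benzyl ether is in place before the acyl group arrives. The acyl group is delivered regiospecifically next to the methoxy group, because the carboxylate adds to the aryne carbon remote from it. No strong Lewis acid is used.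
- Weak points: A1 requires a methylphloroglucinol with three different oxygen substituents plus a C-silyl group. That is more differentiation than the target needs, since the hydroxyl created by the insertion is methylated at once. The carboxylate must attack an aryne carbon flanked by the methyl group. Simple O-arylation of the acid competes with insertion, the more so for an alpha-branched acid.
- Comparison: this road is better in one respect, since it avoids the selective mono-benzylation of step 2. Against that, the chosen plan reaches 5 in three classical steps from a commercial triol, uses the built-in acidity difference, and has a fallback. Alternative 1 also leaves the bridge and ring B unaddressed.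

**Alternative 2: twofold decarboxylative ketone synthesis.** The cut is through both carbonyl–CH(CH3)2 bonds. The bis(S-pyridin-2-yl thioester) A4 of the tetrabenzyl-protected diarylmethane diacid would couple with two equivalents of the N-acyloxyphthalimide A5 under reductive nickel catalysis in an electrochemical cell. The product is the tetrabenzyl ether A6, and fourfold hydrogenolysis would give 14.

- Merits: both ketones are made late, in one operation, under reductive and non-acidic conditions. No Lewis acid meets the methyl ethers or the diarylmethane. In this respect it is as good as or better than the chosen plan.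
- Weak points: each thioester carbonyl lies between two ortho alkoxy groups. Oxidative addition and capture of the secondary isopropyl radical are both hindered, and a twofold coupling multiplies every inefficiency. More seriously, the step does not touch the real problem. A4 already contains the unsymmetrical diarylmethane with six differentiated oxygens, so a separate bridge construction and a long protecting-group sequence must precede it.
- Comparison: the chosen plan makes its two ketones by acylation at positions with no regiochemical choice, and its key step builds the bridge-bearing ring itself.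

**Alternative 3: benzannulation to build ring A.** The cut is through ring A at C2–C3 and C1–C6. The cyclobutenone A7, carrying the protected ring B benzyl group on C4, would be heated with 1-methoxyprop-1-yne A8. Ring opening, ketene–alkyne cycloaddition, a second ring opening and 6π closure would give phenol A9. Acylation at ring A C6 and debenzylation would follow.

- Merits: the ring A oxygen pattern arises by construction. The single free hydroxyl comes from the cyclobutenone carbonyl and the two methyl ethers from the enol ether and the ynol ether. This is more elegant than the selective benzylation of the chosen plan, and the bridge is in place from the start.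
- Weak points: A7 must carry a hexasubstituted benzyl group, which presupposes a ring B benzylic electrophile and a cyclobutenone alkylation. A8 is a volatile and sensitive ynol ether. The late acylation at C6 must compete with the free C3 hydroxyl and needs a Lewis acid in the presence of three benzyl ethers, two of them chelation-labile.
- Comparison: the chosen plan uses only classical phenol chemistry on ring A, builds the ring that needs no oxygen differentiation (ring B), and is shorter.

Key step: step 6

## Route

Assumption: compounds 1, 7 (racemate) and 9 are taken as commercial. Silyl enol ether 10 is expected as a mixture of two regioisomers and their E/Z forms, all of which lead to 12; it is drawn as the (3Z)-pent-3-enyl isomer.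

Step 1
Reactants: 1 2-methylbenzene-1,3,5-triol (2-methylphloroglucinol); 2 2-methylpropanoyl chloride (isobutyryl chloride)
Product: 3 2-methyl-1-(2,4,6-trihydroxy-3-methylphenyl)propan-1-one
Conditions: AlCl3, PhNO2, 60 °C; aq. HCl work-up
Reagents that add atoms: none
Why: Friedel–Crafts acylation of a phloroglucinol; the two free ring carbons of 1 are equivalent, and the chelated acyl group of 3 deactivates the ring toward a second acylation.

Step 2
Reactants: 3 2-methyl-1-(2,4,6-trihydroxy-3-methylphenyl)propan-1-one
Product: 4 1-[4-(benzyloxy)-2,6-dihydroxy-3-methylphenyl]-2-methylpropan-1-one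
Conditions: BnBr (1.0 equiv), K2CO3 (1.0 equiv), DMF, 0 °C to rt
Reagents that add atoms: benzyl bromide, BrCc1ccccc1
Why: Williamson ether synthesis gated by acidity; the hydroxyl para to the ketone is the most acidic and the only one not next to the acyl group, so one equivalent of base should ionise it alone, and the dipolar aprotic solvent should favour O- over C-benzylation.

Step 3
Reactants: 4 1-[4-(benzyloxy)-2,6-dihydroxy-3-methylphenyl]-2-methylpropan-1-one
Product: 5 1-[4-(benzyloxy)-2,6-dimethoxy-3-methylphenyl]-2-methylpropan-1-one
Conditions: Me2SO4 (excess), K2CO3, acetone, reflux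
Reagents that add atoms: dimethyl sulfate, COS(=O)(=O)OC
Why: exhaustive Williamson O-methylation of the two chelated ortho hydroxyls; excess hard methylating agent in refluxing acetone is the standard way to alkylate hydrogen-bonded phenols and should leave the free ring carbon untouched.

Step 4
Reactants: 5 1-[4-(benzyloxy)-2,6-dimethoxy-3-methylphenyl]-2-methylpropan-1-one
Product: 6 1-[4-(benzyloxy)-3-iodo-2,6-dimethoxy-5-methylphenyl]-2-methylpropan-1-one
Conditions: NIS, TFA (cat.), MeCN, rt
Reagents that add atoms: N-iodosuccinimide, O=C1CCC(=O)N1I
Why: electrophilic aromatic iodination at the only free ring position, which has two ortho and one para alkoxy groups; the ketone is meta to it and twisted out of conjugation, so it deactivates little.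

Step 5
Reactants: 6 1-[4-(benzyloxy)-3-iodo-2,6-dimethoxy-5-methylphenyl]-2-methylpropan-1-one; 7 pent-1-en-3-ol (racemic)
Product: 8 1-[2-(benzyloxy)-4,6-dimethoxy-3-methyl-5-(2-methylpropanoyl)phenyl]pentan-3-one
Conditions: Pd(OAc)2 (5 mol%), Bu4NCl, NaHCO3, DMF, 80 °C
Reagents that add atoms: none
Why: Heck reaction of an aryl iodide with a secondary allylic alcohol under ligand-free phase-transfer conditions; the aryl group adds to the terminal alkene carbon, beta-hydride elimination toward the carbinol carbon gives an enol, and tautomerisation gives the saturated ketone directly while removing the stereocenter of 7.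

Step 6
Reactants: 8 1-[2-(benzyloxy)-4,6-dimethoxy-3-methyl-5-(2-methylpropanoyl)phenyl]pentan-3-one; 9 propanedioyl dichloride (malonyl dichloride)
Product: 12 1-[4-(benzyloxy)-2,6-dimethoxy-3-methyl-5-[(2,4,6-trihydroxy-3-methylphenyl)methyl]phenyl]-2-methylpropan-1-one, via trimethylsilyl enol ether 10 (not isolated), via 3,5-dioxoheptanoyl chloride 11 (not isolated)
Conditions: LiN(SiMe3)2, Me3SiCl, THF, −78 °C; volatiles removed, pentane filtration, Et2O; 9 (1.0 equiv), −20 °C to rt; H2O quench under argon
Reagents that add atoms: chlorotrimethylsilane, C[Si](C)(C)Cl (its silyl group is carried only by intermediate 10)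
Why: Kinetic deprotonation with in-situ silylation should convert only the pentan-3-one into 10, because the ring A ketone has a single tertiary alpha hydrogen shielded by two ortho methoxy groups; either regioisomer of 10 serves, since both alpha carbons are acylated in the end. One acyl chloride end of 9 C-acylates 10 with loss of Me3SiCl and gives the 2-substituted 1,3-diketone acid chloride 11; its enol toward the remaining alpha methylene then attacks the second acyl chloride in a 6-(enolendo)-exo-trig acyl substitution, closing ring B as the cyclohexane-1,3,5-trione, which enolises irreversibly to the benzenetriol 12. The closest known reaction type is the Effenberger annulation of ketone silyl enol ethers with malonyl dichloride, which gives bicyclo[3.3.1]nonane-2,4,9-triones from cyclohexanone derivatives and 2,4-dialkylphloroglucinols from open-chain dialkyl ketones. The step needs closure through carbon and not through the enol oxygen, which would give a 4-hydroxy-2-pyranone. The substrate favours carbon because both alpha carbons are secondary, so the diketone of 11 is 2-substituted, less enolised toward its central carbon and crowded at oxygen, and because only the carbon closure ends in an aromatic ring. No stereocenter is formed; the one in 11 disappears on aromatisation. One equivalent of 9 and low temperature are chosen so that the nucleophilic product is not acylated again and the HCl released has little time to attack the diarylmethane bond.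

Step 7
Reactants: 12 1-[4-(benzyloxy)-2,6-dimethoxy-3-methyl-5-[(2,4,6-trihydroxy-3-methylphenyl)methyl]phenyl]-2-methylpropan-1-one; 2 2-methylpropanoyl chloride (isobutyryl chloride)
Product: 13 1-[3-[[2-(benzyloxy)-4,6-dimethoxy-3-methyl-5-(2-methylpropanoyl)phenyl]methyl]-2,4,6-trihydroxy-5-methylphenyl]-2-methylpropan-1-one
Conditions: TiCl4, CH2Cl2, −20 to 0 °C (acid chloride and TiCl4 premixed); aq. HCl work-up
Reagents that add atoms: none
Why: Friedel–Crafts acylation at C5', the only unsubstituted aromatic carbon in the molecule; TiCl4 is chosen over AlCl3 because it is far less prone to cleave methyl ethers ortho to a ketone or an unchelated benzyl ether at this temperature, and any O-acylated ring B material should rearrange or hydrolyse on work-up.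

Step 8
Reactants: 13 1-[3-[[2-(benzyloxy)-4,6-dimethoxy-3-methyl-5-(2-methylpropanoyl)phenyl]methyl]-2,4,6-trihydroxy-5-methylphenyl]-2-methylpropan-1-one
Product: 14 1-[3-[[2-hydroxy-4,6-dimethoxy-3-methyl-5-(2-methylpropanoyl)phenyl]methyl]-2,4,6-trihydroxy-5-methylphenyl]-2-methylpropan-1-one
Conditions: H2 (1 atm), 10% Pd/C, EtOAc, rt
Reagents that add atoms: none
Why: catalytic hydrogenolysis of a benzyl aryl ether under neutral conditions; the ring B ketone is a chelated vinylogous acid and the ring A ketone is hindered and twisted, so neither should be reduced, and no stereocenter is involved.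

## Compound list

1 | 2-methylbenzene-1,3,5-triol (2-methylphloroglucinol) | Cc1c(O)cc(O)cc1O | starting material
2 | 2-methylpropanoyl chloride (isobutyryl chloride) | CC(C)C(=O)Cl | starting material
3 | 2-methyl-1-(2,4,6-trihydroxy-3-methylphenyl)propan-1-one | CC(C)C(=O)c1c(O)cc(O)c(C)c1O | intermediate
4 | 1-[4-(benzyloxy)-2,6-dihydroxy-3-methylphenyl]-2-methylpropan-1-one | CC(C)C(=O)c1c(O)cc(OCc2ccccc2)c(C)c1O | intermediate
5 | 1-[4-(benzyloxy)-2,6-dimethoxy-3-methylphenyl]-2-methylpropan-1-one | CC(C)C(=O)c1c(OC)cc(OCc2ccccc2)c(C)c1OC | intermediate
6 | 1-[4-(benzyloxy)-3-iodo-2,6-dimethoxy-5-methylphenyl]-2-methylpropan-1-one | CC(C)C(=O)c1c(OC)c(I)c(OCc2ccccc2)c(C)c1OC | intermediate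
7 | pent-1-en-3-ol (racemic) | C=CC(O)CC | starting material
8 | 1-[2-(benzyloxy)-4,6-dimethoxy-3-methyl-5-(2-methylpropanoyl)phenyl]pentan-3-one | CCC(=O)CCc1c(OCc2ccccc2)c(C)c(OC)c(C(=O)C(C)C)c1OC | intermediate
9 | propanedioyl dichloride (malonyl dichloride) | O=C(Cl)CC(=O)Cl | starting material
10 | 1-[4-(benzyloxy)-2,6-dimethoxy-3-methyl-5-[(3Z)-3-(trimethylsilyloxy)pent-3-en-1-yl]phenyl]-2-methylpropan-1-one (one isomer of the mixture drawn; not isolated) | C/C=C(\O[Si](C)(C)C)CCc1c(OCc2ccccc2)c(C)c(OC)c(C(=O)C(C)C)c1OC | intermediate
11 | 7-[2-(benzyloxy)-4,6-dimethoxy-3-methyl-5-(2-methylpropanoyl)phenyl]-4-methyl-3,5-dioxoheptanoyl chloride (racemic; not isolated) | CC(C(=O)CC(=O)Cl)C(=O)CCc1c(OCc2ccccc2)c(C)c(OC)c(C(=O)C(C)C)c1OC | intermediate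
12 | 1-[4-(benzyloxy)-2,6-dimethoxy-3-methyl-5-[(2,4,6-trihydroxy-3-methylphenyl)methyl]phenyl]-2-methylpropan-1-one | COc1c(C)c(OCc2ccccc2)c(Cc3c(O)c(C)c(O)cc3O)c(OC)c1C(=O)C(C)C | intermediate
13 | 1-[3-[[2-(benzyloxy)-4,6-dimethoxy-3-methyl-5-(2-methylpropanoyl)phenyl]methyl]-2,4,6-trihydroxy-5-methylphenyl]-2-methylpropan-1-one | COc1c(C)c(OCc2ccccc2)c(Cc3c(O)c(C)c(O)c(C(=O)C(C)C)c3O)c(OC)c1C(=O)C(C)C | intermediate
14 | 1-[3-[[2-hydroxy-4,6-dimethoxy-3-methyl-5-(2-methylpropanoyl)phenyl]methyl]-2,4,6-trihydroxy-5-methylphenyl]-2-methylpropan-1-one | COc1c(C)c(O)c(Cc2c(O)c(C)c(O)c(C(=O)C(C)C)c2O)c(OC)c1C(=O)C(C)C | target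

## Step count and least certain steps

Total: 8 steps. Longest linear sequence: 8 steps, from 1 to 14; compounds 2, 7 and 9 are commercial.

**Step 6 (key step).** The most likely failure is closure of the second acyl chloride through the enol oxygen, because the enol of a 1,3-diketone toward its central carbon is normally the dominant tautomer and places that oxygen within reach. Two further risks are protodesilylation of 10 by released HCl, which simply returns 8, and acid-induced cleavage at the new Ar–CH2–Ar bond by ipso-protonation of the very electron-rich ring B.

The fallback gives up the de novo construction of ring B and attaches the preformed ring B monomer 3. It sets out from 6. Reductive carbonylation (CO, Bu3SnH, Pd(PPh3)4, toluene, 50 °C) should give 2-(benzyloxy)-4,6-dimethoxy-3-methyl-5-(2-methylpropanoyl)benzaldehyde F1. Reduction with NaBH4 in MeOH at 0 °C, which should spare the hindered ring A ketone, gives 1-[4-(benzyloxy)-3-(hydroxymethyl)-2,6-dimethoxy-5-methylphenyl]-2-methylpropan-1-one F2. Acid-catalysed Friedel–Crafts benzylation of 3 with F2 (TsOH cat., CH2Cl2, rt) then forms the bridge. F2 has no free ring position and 3 has a single nucleophilic carbon, so only the cross-coupled diarylmethane can form. The product is 13, where the route is rejoined before step 8.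

**Step 5.** Insertion of the alkene into a doubly ortho-substituted aryl–palladium bond may be slow. That gives time for hydrodeiodination, for cyclopalladation onto the phenyl ring of the neighbouring benzyl ether, and for beta-hydride elimination away from the carbinol carbon.

The fallback sets out from 6 and uses an electron-poor alkene, which inserts faster and can eliminate in only one direction. Heck reaction with pent-1-en-3-one (Pd(OAc)2, Bu4NCl, NaHCO3, DMF, 80 °C) should give (1E)-1-[2-(benzyloxy)-4,6-dimethoxy-3-methyl-5-(2-methylpropanoyl)phenyl]pent-1-en-3-one F3. Conjugate reduction with [(Ph3P)CuH]6 in THF at rt, which does not touch the benzyl ether, returns the route to 8.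

**Step 7.** The Lewis acid may remove the ring A benzyl group before C5' is acylated, and the benzyl cation would then be transferred to C5', the only free ring carbon. The diarylmethane bond may also be cleaved by ipso attack on ring B.

The fallback sets out from 12 and replaces the acylium electrophile by a nitrilium ion (Houben–Hoesch reaction). Isobutyronitrile, ZnCl2 and HCl gas in Et2O at 0 °C should give the ketiminium salt 1-[3-[[2-(benzyloxy)-4,6-dimethoxy-3-methyl-5-(2-methylpropanoyl)phenyl]methyl]-2,4,6-trihydroxy-5-methylphenyl]-2-methylpropan-1-iminium chloride F4. Hydrolysis in warm water returns the route to 13.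

**Step 2.** Alkylation may run on to a second oxygen or to the free ring carbon, because the mono-ether 4 still has two acidic hydroxyls and a nucleophilic C–H.

The fallback sets out from 3 and differentiates the oxygens by size, not by acidity. A bulky silyl chloride (iPr3SiCl, imidazole, DMF) should reach only the hydroxyl that is not next to the acyl group, and any silylation of a chelated hydroxyl is reversible on mild methanolysis. This gives 1-[2,6-dihydroxy-3-methyl-4-[(triisopropylsilyl)oxy]phenyl]-2-methylpropan-1-one F5. Methylation (Me2SO4, K2CO3, dry acetone) gives 1-[2,6-dimethoxy-3-methyl-4-[(triisopropylsilyl)oxy]phenyl]-2-methylpropan-1-one F6. Desilylation (Bu4NF, THF) gives 1-(4-hydroxy-2,6-dimethoxy-3-methylphenyl)-2-methylpropan-1-one F7. Benzylation (BnBr, K2CO3, DMF) returns the route to 5, at a cost of two extra steps.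

## Further compounds

F1 | step 6 | 2-(benzyloxy)-4,6-dimethoxy-3-methyl-5-(2-methylpropanoyl)benzaldehyde | CC(C)C(=O)c1c(OC)c(C=O)c(OCc2ccccc2)c(C)c1OC
F2 | step 6 | 1-[4-(benzyloxy)-3-(hydroxymethyl)-2,6-dimethoxy-5-methylphenyl]-2-methylpropan-1-one | CC(C)C(=O)c1c(OC)c(CO)c(OCc2ccccc2)c(C)c1OC
F3 | step 5 | (1E)-1-[2-(benzyloxy)-4,6-dimethoxy-3-methyl-5-(2-methylpropanoyl)phenyl]pent-1-en-3-one | CCC(=O)/C=C/c1c(OCc2ccccc2)c(C)c(OC)c(C(=O)C(C)C)c1OC
F4 | step 7 | 1-[3-[[2-(benzyloxy)-4,6-dimethoxy-3-methyl-5-(2-methylpropanoyl)phenyl]methyl]-2,4,6-trihydroxy-5-methylphenyl]-2-methylpropan-1-iminium chloride | COc1c(C)c(OCc2ccccc2)c(Cc3c(O)c(C)c(O)c(C(=[NH2+])C(C)C)c3O)c(OC)c1C(=O)C(C)C.[Cl-]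
F5 | step 2 | 1-[2,6-dihydroxy-3-methyl-4-[(triisopropylsilyl)oxy]phenyl]-2-methylpropan-1-one | CC(C)C(=O)c1c(O)cc(O[Si](C(C)C)(C(C)C)C(C)C)c(C)c1O
F6 | step 2 | 1-[2,6-dimethoxy-3-methyl-4-[(triisopropylsilyl)oxy]phenyl]-2-methylpropan-1-one | CC(C)C(=O)c1c(OC)cc(O[Si](C(C)C)(C(C)C)C(C)C)c(C)c1OC
F7 | step 2 | 1-(4-hydroxy-2,6-dimethoxy-3-methylphenyl)-2-methylpropan-1-one | CC(C)C(=O)c1c(OC)cc(O)c(C)c1OC
A1 | alternative 1 | 3-(benzyloxy)-5-methoxy-2-methyl-6-(trimethylsilyl)phenyl trifluoromethanesulfonate | COc1cc(OCc2ccccc2)c(C)c(OS(=O)(=O)C(F)(F)F)c1[Si](C)(C)C
A2 | alternative 1 | 2-methylpropanoic acid (isobutyric acid) | CC(C)C(=O)O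
A3 | alternative 1 | 1-[4-(benzyloxy)-2-hydroxy-6-methoxy-3-methylphenyl]-2-methylpropan-1-one | COc1cc(OCc2ccccc2)c(C)c(O)c1C(=O)C(C)C
A4 | alternative 2 | S-pyridin-2-yl 2,4,6-tris(benzyloxy)-3-[[2-(benzyloxy)-4,6-dimethoxy-3-methyl-5-[(pyridin-2-ylsulfanyl)carbonyl]phenyl]methyl]-5-methylbenzenecarbothioate | COc1c(C)c(OCc2ccccc2)c(Cc3c(OCc4ccccc4)c(C)c(OCc4ccccc4)c(C(=O)Sc4ccccn4)c3OCc5ccccc5)c(OC)c1C(=O)Sc6ccccn6
A5 | alternative 2 | 1,3-dioxoisoindolin-2-yl 2-methylpropanoate | CC(C)C(=O)ON1C(=O)c2ccccc2C1=O
A6 | alternative 2 | 1-[2,4,6-tris(benzyloxy)-3-[[2-(benzyloxy)-4,6-dimethoxy-3-methyl-5-(2-methylpropanoyl)phenyl]methyl]-5-methylphenyl]-2-methylpropan-1-one | COc1c(C)c(OCc2ccccc2)c(Cc3c(OCc4ccccc4)c(C)c(OCc4ccccc4)c(C(=O)C(C)C)c3OCc5ccccc5)c(OC)c1C(=O)C(C)C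
A7 | alternative 3 | 3-methoxy-4-[[2,4,6-tris(benzyloxy)-3-methyl-5-(2-methylpropanoyl)phenyl]methyl]cyclobut-2-en-1-one (racemic) | COC1=CC(=O)C1Cc2c(OCc3ccccc3)c(C)c(OCc3ccccc3)c(C(=O)C(C)C)c2OCc4ccccc4
A8 | alternative 3 | 1-methoxyprop-1-yne | CC#COC
A9 | alternative 3 | 1-[2,4,6-tris(benzyloxy)-3-[(2-hydroxy-4,6-dimethoxy-3-methylphenyl)methyl]-5-methylphenyl]-2-methylpropan-1-one | COc1cc(OC)c(Cc2c(OCc3ccccc3)c(C)c(OCc3ccccc3)c(C(=O)C(C)C)c2OCc4ccccc4)c(O)c1C
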